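Cuts: C12–C13 (butenolide from the decalin core) first, then C4–C5 and C9–C10 (both rings in one operation), then the open chain at C3–C4, C1–C2, C5–C10 and C9–C11.
Feature used (labdane numbering): rings A and B form a trans-decalin whose contiguous centres C4, C5, C10, C9 and exocyclic C8=C17 are the chair–chair fold of an acyclic 5(10),8(9)-diene; C19, held as an ester beside a C3 ketone, makes C4 a 1,3-dicarbonyl carbon from which a radical can be generated.
Forward: the chain is built linearly from pent-4-yn-1-ol (C5–C8 and C17 by carboalumination, C11–C12 from ethylene oxide, C10/C20/C1 from 2-bromoallyl alcohol, C2–C3 by Johnson–Claisen, C4/C18/C19 from a chiral propionate). Ring A and then ring B close in step 12; C3 is then deoxygenated, C19 reduced and acetylated, the butenolide coupled at C12 and C20 oxidised last.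
Stereochemistry: alkene geometry (syn-carboalumination, chair Claisen) is relayed to C5, C10 and C9 by the fold; the (+)-8-phenylmenthyl ester sets the absolute sense at C4 and thereby of all four centres.

Key step: step 12

Remark: the (+)-auxiliary is assumed to deliver the ent series in step 12; if the sense were the opposite, the enantiomeric auxiliary would be used, and a minor diastereomer stays separable because the auxiliary remains attached until step 16.

Step 1
Reactants: 1 pent-4-yn-1-ol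
Product: 2 tert-butyldimethyl(pent-4-yn-1-yloxy)silane
Conditions: TBSCl, imidazole, CH2Cl2, 0 → 25 °C
Reagents that add atoms: tert-butyldimethylsilyl chloride, CC(C)(C)[Si](C)(C)Cl
Why: Standard silylation of a primary alcohol masks the future C5 oxygen against the organoaluminium reagents of step 2.

Step 2
Reactants: 2 tert-butyldimethyl(pent-4-yn-1-yloxy)silane
Product: 5 (E)-7-(tert-butyldimethylsilyloxy)-4-methylhept-3-en-1-ol, via alkenyldimethylalane 3 (not isolated), via lithium alkenylalanate 4 (not isolated)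
Conditions: Me3Al (2.5 equiv), Cp2ZrCl2 (0.25 equiv), CH2Cl2, 0 → 25 °C; volatiles off, hexane; n-BuLi, −78 → 0 °C; ethylene oxide, THF, −30 → 25 °C; H2O
Reagents that add atoms: trimethylaluminium, C[Al](C)C; n-butyllithium (butyl and lithium only in 4), [Li]CCCC; ethylene oxide, C1CO1
Why: Zirconium-catalysed syn-carboalumination (Negishi carboalumination) places methyl and aluminium cis across the terminal alkyne, and the derived alanate opens ethylene oxide with retention, which fixes the E geometry of the C8=C9 alkene.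

Step 3
Reactants: 5 (E)-7-(tert-butyldimethylsilyloxy)-4-methylhept-3-en-1-ol
Product: 6 (E)-7-(tert-butyldimethylsilyloxy)-4-methylhept-3-en-1-yl pivalate
Conditions: PivCl, pyridine, DMAP (cat.), CH2Cl2, 0 → 25 °C
Reagents that add atoms: pivaloyl chloride, CC(C)(C)C(Cl)=O
Why: Acylation of the primary alcohol installs a hindered ester at C12 that should survive enolates, saponification and the radical step, and is later removed together with the auxiliary.

Step 4
Reactants: 6 (E)-7-(tert-butyldimethylsilyloxy)-4-methylhept-3-en-1-yl pivalate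
Product: 7 (E)-7-hydroxy-4-methylhept-3-en-1-yl pivalate
Conditions: PPTS (cat.), MeOH, 25 °C
Reagents that add atoms: none
Why: Acid-catalysed methanolysis cleaves the primary TBS ether while the pivalate and the trisubstituted alkene are inert.

Step 5
Reactants: 7 (E)-7-hydroxy-4-methylhept-3-en-1-yl pivalate
Product: 8 (E)-4-methyl-7-oxohept-3-en-1-yl pivalate
Conditions: TEMPO (cat.), PhI(OAc)2, CH2Cl2, 25 °C
Reagents that add atoms: none
Why: Oxoammonium-mediated oxidation stops at the aldehyde and leaves the alkene and ester untouched.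

Step 6
Reactants: 8 (E)-4-methyl-7-oxohept-3-en-1-yl pivalate, 9 2-bromoprop-2-en-1-ol
Product: 11 (E)-7-hydroxy-8-(hydroxymethyl)-4-methylnona-3,8-dien-1-yl pivalate (racemic at the carbinol carbon), via dilithiated allyl alkoxide 10 (not isolated)
Conditions: 9, t-BuLi (3 equiv), Et2O, −78 → 0 °C; then 8, −78 °C; H2O
Reagents that add atoms: tert-butyllithium (lithium only in 10), [Li]C(C)(C)C
Why: Bromine–lithium exchange on the lithium alkoxide of 9 gives a 2-lithioallyl alkoxide that adds 1,2 to the aldehyde far faster than to the pivalate at −78 °C; the new carbinol centre is racemic and is erased in step 8.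

Step 7
Reactants: 11 (E)-7-hydroxy-8-(hydroxymethyl)-4-methylnona-3,8-dien-1-yl pivalate
Product: 12 (E)-8-[(tert-butyldiphenylsilyloxy)methyl]-7-hydroxy-4-methylnona-3,8-dien-1-yl pivalate
Conditions: TBDPSCl (1.05 equiv), imidazole, CH2Cl2, 0 °C
Reagents that add atoms: tert-butyldiphenylsilyl chloride, CC(C)(C)[Si](Cl)(c1ccccc1)c1ccccc1
Why: The bulky silyl chloride reacts selectively with the primary allylic hydroxyl (future C20) and leaves the secondary allylic alcohol free for the rearrangement.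

Step 8
Reactants: 12 (E)-8-[(tert-butyldiphenylsilyloxy)methyl]-7-hydroxy-4-methylnona-3,8-dien-1-yl pivalate
Product: 14 ethyl (4Z,8E)-4-[(tert-butyldiphenylsilyloxy)methyl]-8-methyl-11-(pivaloyloxy)undeca-4,8-dienoate, via ketene acetal 13 (not isolated)
Conditions: MeC(OEt)3 (excess), EtCO2H (cat.), 140 °C, EtOH distilled off
Reagents that add atoms: triethyl orthoacetate, CCOC(C)(OCC)OCC
Why: Johnson–Claisen rearrangement through a chair transition state with the C6 chain pseudo-equatorial (an axial chain would clash with the ethoxy group) forms C1–C2 and places C1 trans to C6 on the new C5=C10 alkene, the geometry required for a trans ring fusion.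

Step 9
Reactants: 14 ethyl (4Z,8E)-4-[(tert-butyldiphenylsilyloxy)methyl]-8-methyl-11-(pivaloyloxy)undeca-4,8-dienoate
Product: 15 (4Z,8E)-4-[(tert-butyldiphenylsilyloxy)methyl]-8-methyl-11-(pivaloyloxy)undeca-4,8-dienoic acid
Conditions: LiOH (1.5 equiv), THF/MeOH/H2O, 0 → 25 °C; then 1 M HCl to pH 3
Reagents that add atoms: lithium hydroxide (hydroxide oxygen), [Li+].[OH-]
Why: Saponification of the unhindered ethyl ester is much faster than that of the pivalate, so only the C3 carboxyl is released.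

Step 10
Reactants: 16 (+)-8-phenylmenthol
Product: 17 (1S,2R,5S)-5-methyl-2-(2-phenylpropan-2-yl)cyclohexyl propanoate
Conditions: EtCOCl, pyridine, DMAP (cat.), CH2Cl2, 0 → 25 °C
Reagents that add atoms: propanoyl chloride, CCC(Cl)=O
Why: DMAP-catalysed acylation of the hindered secondary alcohol gives the propionate that will supply C4, C18 and C19.

Step 11
Reactants: 15 (4Z,8E)-4-[(tert-butyldiphenylsilyloxy)methyl]-8-methyl-11-(pivaloyloxy)undeca-4,8-dienoic acid, 17 (1S,2R,5S)-5-methyl-2-(2-phenylpropan-2-yl)cyclohexyl propanoate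
Product: 20 (1S,2R,5S)-5-methyl-2-(2-phenylpropan-2-yl)cyclohexyl (6Z,10E)-6-[(tert-butyldiphenylsilyloxy)methyl]-2,10-dimethyl-3-oxo-13-(pivaloyloxy)trideca-6,10-dienoate (both C2 epimers), via acyl imidazolide 18 (not isolated), via lithium enolate 19 (not isolated)
Conditions: 15, CDI, THF, 25 °C; separately 17 (2.2 equiv), LiN(i-Pr)2, THF, −78 °C; combine, −78 → −20 °C; aq. NH4Cl
Reagents that add atoms: 1,1'-carbonyldiimidazole (imidazolyl only in 18), O=C(n1ccnc1)n1ccnc1; lithium diisopropylamide (lithium only in 19), CC(C)[N-]C(C)C.[Li+]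
Why: Crossed Claisen-type C-acylation of an ester enolate by an acyl imidazolide forms C3–C4; the second equivalent of enolate deprotonates the keto ester as it forms, which prevents further reaction, and the excess 17 is recovered.

Step 12
Reactants: 20 (1S,2R,5S)-5-methyl-2-(2-phenylpropan-2-yl)cyclohexyl (6Z,10E)-6-[(tert-butyldiphenylsilyloxy)methyl]-2,10-dimethyl-3-oxo-13-(pivaloyloxy)trideca-6,10-dienoate
Product: 21 (+)-8-phenylmenthyl 20-(tert-butyldiphenylsilyloxy)-3-oxo-12-(pivaloyloxy)-13,14,15,16-tetranor-ent-labd-8(17)-en-19-oate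
Conditions: Mn(OAc)3·2H2O (2.2 equiv), Cu(OAc)2·H2O (1 equiv), degassed AcOH, 25 °C
Reagents that add atoms: none
Why: Enolisation of 20 (both C4 epimers converge) and one-electron oxidation by Mn(OAc)3 give the electrophilic tertiary C4 radical, which adds to C5; the resulting tertiary C10 radical adds to C9, and Cu(OAc)2 captures the tertiary C8 radical and delivers the C8=C17 alkene by loss of a C17 hydrogen, the copper being returned to the divalent state by Mn(OAc)3. The closest known reaction type is the Mn(OAc)3/Cu(OAc)2 oxidative free-radical polyene cyclisation of 2-alkyl-3-oxo esters, which is also documented for 8-phenylmenthyl esters. Ring A closes 6-endo-trig (C4–C5) and ring B closes 6-endo-trig (C10–C9), each time because attack at the CH terminus of a trisubstituted alkene leaves a tertiary radical. C5, C10 and C9 follow from the chair–chair fold of the 6Z,10E diene (anti addition across C5=C10 gives the trans fusion, C11 sits equatorial); at C4 the ester takes the axial site because the radical reacts in the dicarbonyl conformation that keeps the ketone oxygen away from the ester, and the absolute sense comes from the aryl group of the auxiliary, which covers one face of the planar C4 radical. The step needs facial selectivity at C4, complete bicyclisation and exocyclic termination: the first is secured by the auxiliary (a minor diastereomer stays separable because the auxiliary is still attached), the second by the absence of ionic intermediates that the β-silyloxy group at C20 would retard, and the third by the preference of the copper-mediated elimination for the unhindered methyl hydrogens.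

Step 13
Reactants: 21 (+)-8-phenylmenthyl 20-(tert-butyldiphenylsilyloxy)-3-oxo-12-(pivaloyloxy)-13,14,15,16-tetranor-ent-labd-8(17)-en-19-oate
Product: 22 (+)-8-phenylmenthyl (3R)-20-(tert-butyldiphenylsilyloxy)-3-hydroxy-12-(pivaloyloxy)-13,14,15,16-tetranor-ent-labd-8(17)-en-19-oate
Conditions: NaBH4, MeOH/THF, 0 °C
Reagents that add atoms: none
Why: Borohydride reduces only the ketone; axial hydride delivery from the face remote from the axial C19 and C20 groups should give the equatorial alcohol, and this centre is removed in step 15, so its configuration does not matter.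

Step 14
Reactants: 22 (+)-8-phenylmenthyl (3R)-20-(tert-butyldiphenylsilyloxy)-3-hydroxy-12-(pivaloyloxy)-13,14,15,16-tetranor-ent-labd-8(17)-en-19-oate
Product: 23 (+)-8-phenylmenthyl (3R)-20-(tert-butyldiphenylsilyloxy)-3-(phenoxythiocarbonyloxy)-12-(pivaloyloxy)-13,14,15,16-tetranor-ent-labd-8(17)-en-19-oate
Conditions: PhOC(S)Cl, pyridine, DMAP (cat.), CH2Cl2, 25 °C
Reagents that add atoms: O-phenyl chlorothionoformate, S=C(Cl)Oc1ccccc1
Why: Thionocarbonate formation under amine conditions avoids a metal alkoxide of the β-hydroxy ester and thus retro-aldol opening of ring A.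

Step 15
Reactants: 23 (+)-8-phenylmenthyl (3R)-20-(tert-butyldiphenylsilyloxy)-3-(phenoxythiocarbonyloxy)-12-(pivaloyloxy)-13,14,15,16-tetranor-ent-labd-8(17)-en-19-oate
Product: 24 (+)-8-phenylmenthyl 20-(tert-butyldiphenylsilyloxy)-12-(pivaloyloxy)-13,14,15,16-tetranor-ent-labd-8(17)-en-19-oate
Conditions: Bu3SnH, AIBN (cat.), toluene, 100 °C
Reagents that add atoms: none
Why: Barton–McCombie deoxygenation turns C3 into a methylene group through a secondary radical that the rigid decalin keeps away from the C8=C17 alkene.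

Step 16
Reactants: 24 (+)-8-phenylmenthyl 20-(tert-butyldiphenylsilyloxy)-12-(pivaloyloxy)-13,14,15,16-tetranor-ent-labd-8(17)-en-19-oate
Product: 25 20-(tert-butyldiphenylsilyloxy)-13,14,15,16-tetranor-ent-labd-8(17)-ene-12,19-diol
Conditions: LiAlH4 (excess), THF, 0 → 65 °C; H2O, aq. NaOH
Reagents that add atoms: none
Why: Hydride reduction cleaves the auxiliary ester to the C19 carbinol and the pivalate to the C12 alcohol in one operation, the auxiliary being recovered; silyl ether and alkene are inert to LiAlH4.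

Step 17
Reactants: 25 20-(tert-butyldiphenylsilyloxy)-13,14,15,16-tetranor-ent-labd-8(17)-ene-12,19-diol
Product: 26 20-(tert-butyldiphenylsilyloxy)-12-iodo-13,14,15,16-tetranor-ent-labd-8(17)-en-19-ol
Conditions: I2 (1.1 equiv), PPh3, imidazole, CH2Cl2, 0 °C
Reagents that add atoms: iodine, [I][I]
Why: Appel-type iodination proceeds by SN2 displacement, which is feasible at the unhindered C12 carbinol but not at the neopentyl, axial C19 carbinol.

Step 18
Reactants: 26 20-(tert-butyldiphenylsilyloxy)-12-iodo-13,14,15,16-tetranor-ent-labd-8(17)-en-19-ol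
Product: 27 19-acetoxy-20-(tert-butyldiphenylsilyloxy)-12-iodo-13,14,15,16-tetranor-ent-labd-8(17)-ene
Conditions: Ac2O, Et3N, DMAP (cat.), CH2Cl2, 0 → 25 °C
Reagents that add atoms: acetic anhydride, CC(=O)OC(C)=O
Why: DMAP-catalysed acetylation esterifies the remaining hindered primary alcohol under conditions too mild to quaternise the amine with the primary iodide.

Step 19
Reactants: 27 19-acetoxy-20-(tert-butyldiphenylsilyloxy)-12-iodo-13,14,15,16-tetranor-ent-labd-8(17)-ene, 28 3-bromofuran-2(5H)-one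
Product: 30 19-acetoxy-20-(tert-butyldiphenylsilyloxy)-ent-labda-8(17),13-dien-16,15-olide, via alkylzinc iodide 29 (not isolated)
Conditions: 27, Zn dust, LiCl, THF, 40 °C; then 28, PdCl2(dppf) (5 mol %), THF, 25–45 °C
Reagents that add atoms: zinc (only in 29), [Zn]
Why: Zinc insertion into the primary C–I bond tolerates acetate, silyl ether and alkene, and Negishi coupling joins C12 to C13 after zerovalent palladium inserts into the alkenyl C–Br bond; the coupling is base-free, so the butenolide is not deprotonated, and the wide-bite-angle dppf ligand favours reductive elimination over β-hydride loss.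

Step 20
Reactants: 30 19-acetoxy-20-(tert-butyldiphenylsilyloxy)-ent-labda-8(17),13-dien-16,15-olide
Product: 31 19-acetoxy-20-hydroxy-ent-labda-8(17),13-dien-16,15-olide
Conditions: HF·pyridine, pyridine/THF, 0 → 25 °C
Reagents that add atoms: none
Why: Fluoride cleaves the neopentyl silyl ether under non-basic buffered conditions, which avoids acetyl migration from O19 to O20 and base damage to the butenolide.

Step 21
Reactants: 31 19-acetoxy-20-hydroxy-ent-labda-8(17),13-dien-16,15-olide
Product: 32 19-acetoxy-20-oxo-ent-labda-8(17),13-dien-16,15-olide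
Conditions: Dess–Martin periodinane, CH2Cl2, 25 °C
Reagents that add atoms: none
Why: Dess–Martin oxidation converts the hindered neopentyl alcohol into the aldehyde, which has a quaternary α-carbon and therefore cannot epimerise or over-oxidise under these conditions.

Compound list
1 | pent-4-yn-1-ol | C#CCCCO | starting material
2 | tert-butyldimethyl(pent-4-yn-1-yloxy)silane | C#CCCCO[Si](C)(C)C(C)(C)C | intermediate
3 | [(E)-5-(tert-butyldimethylsilyloxy)-2-methylpent-1-en-1-yl]dimethylalane | C[Al](C)/C=C(\C)CCCO[Si](C)(C)C(C)(C)C | intermediate (not isolated)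
4 | lithium butyl[(E)-5-(tert-butyldimethylsilyloxy)-2-methylpent-1-en-1-yl]dimethylalanate | [Li+].CCCC[Al-](C)(C)/C=C(\C)CCCO[Si](C)(C)C(C)(C)C | intermediate (not isolated)
5 | (E)-7-(tert-butyldimethylsilyloxy)-4-methylhept-3-en-1-ol | OCC/C=C(\C)CCCO[Si](C)(C)C(C)(C)C | intermediate
6 | (E)-7-(tert-butyldimethylsilyloxy)-4-methylhept-3-en-1-yl pivalate | CC(C)(C)C(=O)OCC/C=C(\C)CCCO[Si](C)(C)C(C)(C)C | intermediate
7 | (E)-7-hydroxy-4-methylhept-3-en-1-yl pivalate | CC(C)(C)C(=O)OCC/C=C(\C)CCCO | intermediate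
8 | (E)-4-methyl-7-oxohept-3-en-1-yl pivalate | CC(C)(C)C(=O)OCC/C=C(\C)CCC=O | intermediate
9 | 2-bromoprop-2-en-1-ol | C=C(Br)CO | starting material
10 | lithium 2-lithioprop-2-en-1-olate | [Li]OCC(=C)[Li] | intermediate (not isolated)
11 | (E)-7-hydroxy-8-(hydroxymethyl)-4-methylnona-3,8-dien-1-yl pivalate, racemic at C7 | CC(C)(C)C(=O)OCC/C=C(\C)CCC(O)C(=C)CO | intermediate
12 | (E)-8-[(tert-butyldiphenylsilyloxy)methyl]-7-hydroxy-4-methylnona-3,8-dien-1-yl pivalate, racemic at C7 | CC(C)(C)C(=O)OCC/C=C(\C)CCC(O)C(=C)CO[Si](c1ccccc1)(c1ccccc1)C(C)(C)C | intermediate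
13 | (E)-8-[(tert-butyldiphenylsilyloxy)methyl]-7-[(1-ethoxyvinyl)oxy]-4-methylnona-3,8-dien-1-yl pivalate | C=C(OCC)OC(CC/C(C)=C/CCOC(=O)C(C)(C)C)C(=C)CO[Si](c1ccccc1)(c1ccccc1)C(C)(C)C | intermediate (not isolated)
14 | ethyl (4Z,8E)-4-[(tert-butyldiphenylsilyloxy)methyl]-8-methyl-11-(pivaloyloxy)undeca-4,8-dienoate | CCOC(=O)CC/C(CO[Si](c1ccccc1)(c1ccccc1)C(C)(C)C)=C/CC/C(C)=C/CCOC(=O)C(C)(C)C | intermediate
15 | (4Z,8E)-4-[(tert-butyldiphenylsilyloxy)methyl]-8-methyl-11-(pivaloyloxy)undeca-4,8-dienoic acid | OC(=O)CC/C(CO[Si](c1ccccc1)(c1ccccc1)C(C)(C)C)=C/CC/C(C)=C/CCOC(=O)C(C)(C)C | intermediate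
16 | (+)-8-phenylmenthol, (1S,2R,5S)-5-methyl-2-(2-phenylpropan-2-yl)cyclohexan-1-ol | C[C@H]1CC[C@@H]([C@H](C1)O)C(C)(C)c1ccccc1 | starting material
17 | (1S,2R,5S)-5-methyl-2-(2-phenylpropan-2-yl)cyclohexyl propanoate | CCC(=O)O[C@H]1C[C@@H](C)CC[C@@H]1C(C)(C)c1ccccc1 | intermediate
18 | N-acylimidazole of acid 15 | O=C(CC/C(CO[Si](c1ccccc1)(c1ccccc1)C(C)(C)C)=C/CC/C(C)=C/CCOC(=O)C(C)(C)C)n1ccnc1 | intermediate (not isolated)
19 | lithium enolate of propanoate 17 | CC=C(O[Li])O[C@H]1C[C@@H](C)CC[C@@H]1C(C)(C)c1ccccc1 | intermediate (not isolated)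
20 | (1S,2R,5S)-5-methyl-2-(2-phenylpropan-2-yl)cyclohexyl (6Z,10E)-6-[(tert-butyldiphenylsilyloxy)methyl]-2,10-dimethyl-3-oxo-13-(pivaloyloxy)trideca-6,10-dienoate, both C2 epimers | C[C@H]1CC[C@@H]([C@H](C1)OC(=O)C(C)C(=O)CC/C(CO[Si](c1ccccc1)(c1ccccc1)C(C)(C)C)=C/CC/C(C)=C/CCOC(=O)C(C)(C)C)C(C)(C)c1ccccc1 | intermediate
21 | (+)-8-phenylmenthyl 20-(tert-butyldiphenylsilyloxy)-3-oxo-12-(pivaloyloxy)-13,14,15,16-tetranor-ent-labd-8(17)-en-19-oate (trans-decalin; C19 ester, C20 and C11 on one face, H5, H9 and C18 on the other) | C=C1CC[C@@H]2[C@](C)(C(=O)O[C@H]3C[C@@H](C)CC[C@@H]3C(C)(C)c3ccccc3)C(=O)CC[C@@]2(CO[Si](c3ccccc3)(c3ccccc3)C(C)(C)C)[C@@H]1CCOC(=O)C(C)(C)C | intermediate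
22 | (+)-8-phenylmenthyl (3R)-20-(tert-butyldiphenylsilyloxy)-3-hydroxy-12-(pivaloyloxy)-13,14,15,16-tetranor-ent-labd-8(17)-en-19-oate (equatorial 3-OH) | C=C1CC[C@@H]2[C@](C)(C(=O)O[C@H]3C[C@@H](C)CC[C@@H]3C(C)(C)c3ccccc3)[C@H](O)CC[C@@]2(CO[Si](c3ccccc3)(c3ccccc3)C(C)(C)C)[C@@H]1CCOC(=O)C(C)(C)C | intermediate
23 | (+)-8-phenylmenthyl (3R)-20-(tert-butyldiphenylsilyloxy)-3-(phenoxythiocarbonyloxy)-12-(pivaloyloxy)-13,14,15,16-tetranor-ent-labd-8(17)-en-19-oate | C=C1CC[C@@H]2[C@](C)(C(=O)O[C@H]3C[C@@H](C)CC[C@@H]3C(C)(C)c3ccccc3)[C@H](OC(=S)Oc3ccccc3)CC[C@@]2(CO[Si](c3ccccc3)(c3ccccc3)C(C)(C)C)[C@@H]1CCOC(=O)C(C)(C)C | intermediate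
24 | (+)-8-phenylmenthyl 20-(tert-butyldiphenylsilyloxy)-12-(pivaloyloxy)-13,14,15,16-tetranor-ent-labd-8(17)-en-19-oate | C=C1CC[C@@H]2[C@](C)(C(=O)O[C@H]3C[C@@H](C)CC[C@@H]3C(C)(C)c3ccccc3)CCC[C@@]2(CO[Si](c3ccccc3)(c3ccccc3)C(C)(C)C)[C@@H]1CCOC(=O)C(C)(C)C | intermediate
25 | 20-(tert-butyldiphenylsilyloxy)-13,14,15,16-tetranor-ent-labd-8(17)-ene-12,19-diol | C=C1CC[C@@H]2[C@](C)(CO)CCC[C@@]2(CO[Si](c3ccccc3)(c3ccccc3)C(C)(C)C)[C@@H]1CCO | intermediate
26 | 20-(tert-butyldiphenylsilyloxy)-12-iodo-13,14,15,16-tetranor-ent-labd-8(17)-en-19-ol | C=C1CC[C@@H]2[C@](C)(CO)CCC[C@@]2(CO[Si](c3ccccc3)(c3ccccc3)C(C)(C)C)[C@@H]1CCI | intermediate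
27 | 19-acetoxy-20-(tert-butyldiphenylsilyloxy)-12-iodo-13,14,15,16-tetranor-ent-labd-8(17)-ene | C=C1CC[C@@H]2[C@](C)(COC(C)=O)CCC[C@@]2(CO[Si](c3ccccc3)(c3ccccc3)C(C)(C)C)[C@@H]1CCI | intermediate
28 | 3-bromofuran-2(5H)-one | O=C1OCC=C1Br | starting material
29 | C12 alkylzinc iodide derived from 27 | C=C1CC[C@@H]2[C@](C)(COC(C)=O)CCC[C@@]2(CO[Si](c3ccccc3)(c3ccccc3)C(C)(C)C)[C@@H]1CC[Zn]I | intermediate (not isolated)
30 | 19-acetoxy-20-(tert-butyldiphenylsilyloxy)-ent-labda-8(17),13-dien-16,15-olide | C=C1CC[C@@H]2[C@](C)(COC(C)=O)CCC[C@@]2(CO[Si](c3ccccc3)(c3ccccc3)C(C)(C)C)[C@@H]1CCC1=CCOC1=O | intermediate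
31 | 19-acetoxy-20-hydroxy-ent-labda-8(17),13-dien-16,15-olide | C=C1CC[C@@H]2[C@](C)(COC(C)=O)CCC[C@@]2(CO)[C@@H]1CCC1=CCOC1=O | intermediate
32 | 19-acetoxy-20-oxo-ent-labda-8(17),13-dien-16,15-olide, [(1R,4aR,5R,8aR)-4a-formyl-1-methyl-6-methylidene-5-[2-(2-oxo-2,5-dihydrofuran-3-yl)ethyl]decahydronaphthalen-1-yl]methyl acetate | C=C1CC[C@@H]2[C@](C)(COC(C)=O)CCC[C@@]2(C=O)[C@@H]1CCC1=CCOC1=O | target

Total step count: 21. Longest linear sequence: 20 steps (steps 1–9 and 11–21; step 10 is the side branch).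

Steps most likely to fail

Step 12. The aryl group may shield one face of the tertiary C4 radical incompletely, or closure of ring B next to the silyloxymethyl-bearing C10 may be slow, so that diastereomers or monocyclic oxidation products accumulate. The fallback sets the C4 quaternary centre after the cascade instead of in it. It sets out from acid 15: condensation with Meldrum's acid (EDC·HCl, DMAP, CH2Cl2) should give the acyl Meldrum's acid F1. Heating F1 with (−)-8-phenylmenthol F11, the enantiomer of 16, in toluene (acyl ketene capture) should give the 2-unsubstituted 8-phenylmenthyl 3-oxo ester F2. Mn(OAc)3·2H2O/Cu(OAc)2·H2O with Yb(OTf)3 in CF3CH2OH at 0 °C then cyclises the chelated, metal-bound enolate radical, the best-documented regime for this auxiliary, to the bicyclic 4-unsubstituted keto ester F3; the (−)-auxiliary is used here because this chelated, 2-unsubstituted radical is expected to cyclise with the opposite sense of induction to the radical from 20. C-Methylation of F3 (K2CO3, MeI, acetone) should take place on the face opposite the axial C20 substituent and thus gives F12, the (−)-8-phenylmenthyl analogue of 21, which returns to diol 25 under the conditions of steps 13–16.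

Step 19. Zinc insertion may be sluggish, the alkylzinc may be lost by protonation or β-hydride elimination on palladium, or the bromobutenolide may decompose before coupling. The fallback builds the butenolide by enolate alkylation and sulfoxide elimination. It sets out from iodide 27: α-bromo-γ-butyrolactone with PhSH/Et3N gives 3-(phenylthio)dihydrofuran-2(3H)-one F4. The lithium enolate of F4 (LiN(SiMe3)2, THF/DMPU, −78 → 0 °C) is alkylated by 27 to the 3-alkyl-3-(phenylthio) lactone F5 (C13 epimers). mCPBA (1 equiv, CH2Cl2, −78 °C) oxidises sulfur in preference to the alkene and gives the sulfoxide F6, and thermolysis in toluene at 100 °C over CaCO3 eliminates toward C14 and comes back at 30.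

Step 16. Hydride attack on the axial, doubly neopentyl auxiliary ester may be too slow, and forcing conditions may cleave the silyl ether or let it migrate from O20 to O19. The fallback uses neighbouring-group delivery of hydride before C3 is deoxygenated. It sets out from 21: LiAlH4 in THF at 0 → 25 °C reduces the C3 ketone first, and the C3 alkoxyaluminium hydride then delivers hydride to the adjacent C19 carbonyl through a six-membered array; the pivalate is cleaved as well, giving the 3,12,19-triol F7. Ac2O (2.2 equiv)/pyridine at 0 °C acetylates the two primary hydroxyls to the 12,19-diacetate F8. The hindered C3 hydroxyl is then converted with PhOC(S)Cl/DMAP into the thionocarbonate F9 and removed with Bu3SnH/AIBN to give the 3-deoxy diacetate F10. K2CO3/MeOH comes back at diol 25.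

Further compounds
F1 | step 12 | 5-acyl Meldrum's acid of 15 (enol form), 5-[(4Z,8E)-4-[(tert-butyldiphenylsilyloxy)methyl]-1-hydroxy-8-methyl-11-(pivaloyloxy)undeca-4,8-dienylidene]-2,2-dimethyl-1,3-dioxane-4,6-dione | CC1(C)OC(=O)C(=C(O)CC/C(CO[Si](c2ccccc2)(c2ccccc2)C(C)(C)C)=C/CC/C(C)=C/CCOC(=O)C(C)(C)C)C(=O)O1
F2 | step 12 | (1R,2S,5R)-5-methyl-2-(2-phenylpropan-2-yl)cyclohexyl (6Z,10E)-6-[(tert-butyldiphenylsilyloxy)methyl]-10-methyl-3-oxo-13-(pivaloyloxy)trideca-6,10-dienoate | C[C@@H]1CC[C@H]([C@@H](C1)OC(=O)CC(=O)CC/C(CO[Si](c1ccccc1)(c1ccccc1)C(C)(C)C)=C/CC/C(C)=C/CCOC(=O)C(C)(C)C)C(C)(C)c1ccccc1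
F3 | step 12 | (−)-8-phenylmenthyl 20-(tert-butyldiphenylsilyloxy)-3-oxo-12-(pivaloyloxy)-13,14,15,16,18-pentanor-ent-labd-8(17)-en-19-oate (C4 enolisable) | C=C1CC[C@@H]2C(C(=O)O[C@@H]3C[C@H](C)CC[C@H]3C(C)(C)c3ccccc3)C(=O)CC[C@@]2(CO[Si](c3ccccc3)(c3ccccc3)C(C)(C)C)[C@@H]1CCOC(=O)C(C)(C)C
F4 | step 19 | 3-(phenylthio)dihydrofuran-2(3H)-one | O=C1OCCC1Sc1ccccc1
F5 | step 19 | 19-acetoxy-20-(tert-butyldiphenylsilyloxy)-13-(phenylthio)-ent-labd-8(17)-en-16,15-olide (C13 epimers) | C=C1CC[C@@H]2[C@](C)(COC(C)=O)CCC[C@@]2(CO[Si](c3ccccc3)(c3ccccc3)C(C)(C)C)[C@@H]1CCC1(Sc3ccccc3)CCOC1=O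
F6 | step 19 | 19-acetoxy-20-(tert-butyldiphenylsilyloxy)-13-(phenylsulfinyl)-ent-labd-8(17)-en-16,15-olide (stereoisomers at C13 and sulfur) | C=C1CC[C@@H]2[C@](C)(COC(C)=O)CCC[C@@]2(CO[Si](c3ccccc3)(c3ccccc3)C(C)(C)C)[C@@H]1CCC1(S(=O)c3ccccc3)CCOC1=O
F7 | step 16 | (3R)-20-(tert-butyldiphenylsilyloxy)-13,14,15,16-tetranor-ent-labd-8(17)-ene-3,12,19-triol | C=C1CC[C@@H]2[C@](C)(CO)[C@H](O)CC[C@@]2(CO[Si](c3ccccc3)(c3ccccc3)C(C)(C)C)[C@@H]1CCO
F8 | step 16 | (3R)-12,19-diacetoxy-20-(tert-butyldiphenylsilyloxy)-13,14,15,16-tetranor-ent-labd-8(17)-en-3-ol | C=C1CC[C@@H]2[C@](C)(COC(C)=O)[C@H](O)CC[C@@]2(CO[Si](c3ccccc3)(c3ccccc3)C(C)(C)C)[C@@H]1CCOC(C)=O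
F9 | step 16 | (3R)-12,19-diacetoxy-20-(tert-butyldiphenylsilyloxy)-3-(phenoxythiocarbonyloxy)-13,14,15,16-tetranor-ent-labd-8(17)-ene | C=C1CC[C@@H]2[C@](C)(COC(C)=O)[C@H](OC(=S)Oc3ccccc3)CC[C@@]2(CO[Si](c3ccccc3)(c3ccccc3)C(C)(C)C)[C@@H]1CCOC(C)=O
F10 | step 16 | 12,19-diacetoxy-20-(tert-butyldiphenylsilyloxy)-13,14,15,16-tetranor-ent-labd-8(17)-ene | C=C1CC[C@@H]2[C@](C)(COC(C)=O)CCC[C@@]2(CO[Si](c3ccccc3)(c3ccccc3)C(C)(C)C)[C@@H]1CCOC(C)=O
F11 | step 12 | (−)-8-phenylmenthol, (1R,2S,5R)-5-methyl-2-(2-phenylpropan-2-yl)cyclohexan-1-ol | C[C@@H]1CC[C@H]([C@@H](C1)O)C(C)(C)c1ccccc1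
F12 | step 12 | (−)-8-phenylmenthyl 20-(tert-butyldiphenylsilyloxy)-3-oxo-12-(pivaloyloxy)-13,14,15,16-tetranor-ent-labd-8(17)-en-19-oate | C=C1CC[C@@H]2[C@](C)(C(=O)O[C@@H]3C[C@H](C)CC[C@H]3C(C)(C)c3ccccc3)C(=O)CC[C@@]2(CO[Si](c3ccccc3)(c3ccccc3)C(C)(C)C)[C@@H]1CCOC(=O)C(C)(C)C
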